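**Retrosynthetic overview**
1. Target 13 ⇐ tert-butyl ester 12 by acidolysis, which is the only protecting-group step.
2. Key disconnection: the aryl C–O bond of the depside (not the usual acyl C–O bond), made by Chan–Lam O-arylation of free acid 4 with arylboronic acid 11.
3. 11 ⇐ sterically controlled Ir C–H borylation of arene 9 at its only unhindered C–H; together with line 2 this is a formal meta C–H acyloxylation, so no phenol and no regioselective O-protection are needed.
4. Both side chains ⇐ lateral (benzylic) lithiation/alkylation of the o-toluic acids 1 and 5 with 1-iodohexane and 1-iodobutane.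
5. No ring is formed: both benzene rings are bought intact.

Assumption: the target has no stereogenic element (it is achiral), so "single enantiomer" means the compound as drawn; 1, 2, 5 and 6 are taken as catalogue chemicals.

**Route**

Step 1
Reactants: 1 2,4-dimethoxy-6-methylbenzoic acid; 2 1-iodohexane
Product: 4 2-heptyl-4,6-dimethoxybenzoic acid, via dilithio dianion 3 (not isolated)
Conditions: LDA (2.3 equiv), THF, −78 → 0 °C; then 2 (1.1 equiv), −78 °C → rt; 1 M HCl
Reagents that add atoms: none
Why: Lateral (benzylic) lithiation of an o-toluic acid: the lithium carboxylate directs the second deprotonation to the ortho methyl group and the dianion is C-alkylated by the primary iodide in an SN2 reaction, with no stereocentre formed.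

Step 2
Reactants: 5 2-methoxy-6-methylbenzoic acid; 6 1-iodobutane
Product: 8 2-methoxy-6-pentylbenzoic acid, via dilithio dianion 7 (not isolated)
Conditions: LDA (2.3 equiv), THF, −78 → 0 °C; then 6 (1.1 equiv), −78 °C → rt; 1 M HCl
Reagents that add atoms: none
Why: The same lateral lithiation/SN2 alkylation of the o-toluate dianion extends the methyl group to pentyl, and LDA does not metalate the ring ortho to OMe.

Step 3
Reactants: 8 2-methoxy-6-pentylbenzoic acid
Product: 9 tert-butyl 2-methoxy-6-pentylbenzoate
Conditions: Cl3CC(=NH)OtBu (2 equiv), BF3·OEt2 (5 mol %), CH2Cl2/cyclohexane, rt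
Reagents that add atoms: tert-butyl 2,2,2-trichloroacetimidate, CC(C)(C)OC(=N)C(Cl)(Cl)Cl
Why: Trichloroacetimidate O-alkylation (SN1 transfer of tert-butyl to the carboxylate oxygen) avoids attack at the di-ortho-blocked acyl carbon, and tert-butyl, unlike benzyl, carries no arene C–H that would be borylated in step 4.

Step 4
Reactants: 9 tert-butyl 2-methoxy-6-pentylbenzoate
Product: 11 [4-(tert-butoxycarbonyl)-3-methoxy-5-pentylphenyl]boronic acid, via pinacol boronate 10 (not isolated)
Conditions: [Ir(OMe)(cod)]2 (1.5 mol %), dtbpy (3 mol %), B2pin2 (0.75 equiv), THF, 80 °C; then NaIO4 (3 equiv), THF/H2O 4:1, rt; then 1 M HCl, rt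
Reagents that add atoms: bis(pinacolato)diboron, CC1(C)OB(OC1(C)C)B1OC(C)(C)C(C)(C)O1; water, O
Why: Sterically governed Ir-catalysed aromatic C–H borylation goes to C4, the only ring C–H without an ortho substituent (C3 is next to OMe, C5 next to pentyl), and periodate cleavage of the pinacol in the same pot frees the boronic acid.

Step 5
Reactants: 4 2-heptyl-4,6-dimethoxybenzoic acid; 11 [4-(tert-butoxycarbonyl)-3-methoxy-5-pentylphenyl]boronic acid (1.5 equiv)
Product: 12 tert-butyl 4-[(2-heptyl-4,6-dimethoxybenzoyl)oxy]-2-methoxy-6-pentylbenzoate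
Conditions: Cu(OTf)2 (0.4 equiv), urea (1 equiv), EtOAc, 60 °C, open to air
Reagents that add atoms: none
Why: Chan–Lam oxidative C–O coupling: the carboxylate of 4 binds Cu(II), the aryl group is transferred from boron and C–O reductive elimination from Cu(III) forms the aryl ester at oxygen, so the di-ortho-substituted acyl carbon of 4 is never attacked.

Step 6
Reactants: 12 tert-butyl 4-[(2-heptyl-4,6-dimethoxybenzoyl)oxy]-2-methoxy-6-pentylbenzoate
Product: 13 4-[(2-heptyl-4,6-dimethoxybenzoyl)oxy]-2-methoxy-6-pentylbenzoic acid
Conditions: TFA/CH2Cl2 1:4, 0 °C → rt, 1–2 h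
Reagents that add atoms: none
Why: Acidolysis of the tert-butyl ester (AAL1 cleavage with E1 loss of isobutene) leaves the hindered diaryl ester and the methyl ethers intact, and every free ring position is flanked by two substituents, which blocks Friedel–Crafts tert-butylation.

**Compound list**
1 | 2,4-dimethoxy-6-methylbenzoic acid | Cc1cc(OC)cc(OC)c1C(=O)O | starting material
2 | 1-iodohexane | CCCCCCI | starting material
3 | dilithium salt of the lateral (benzylic) dianion of 1 | [Li+].[Li+].[CH2-]c1cc(OC)cc(OC)c1C(=O)[O-] | intermediate (not isolated)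
4 | 2-heptyl-4,6-dimethoxybenzoic acid | CCCCCCCc1cc(OC)cc(OC)c1C(=O)O | intermediate
5 | 2-methoxy-6-methylbenzoic acid | Cc1cccc(OC)c1C(=O)O | starting material
6 | 1-iodobutane | CCCCI | starting material
7 | dilithium salt of the lateral (benzylic) dianion of 5 | [Li+].[Li+].[CH2-]c1cccc(OC)c1C(=O)[O-] | intermediate (not isolated)
8 | 2-methoxy-6-pentylbenzoic acid | CCCCCc1cccc(OC)c1C(=O)O | intermediate
9 | tert-butyl 2-methoxy-6-pentylbenzoate | CCCCCc1cccc(OC)c1C(=O)OC(C)(C)C | intermediate
10 | tert-butyl 2-methoxy-6-pentyl-4-(4,4,5,5-tetramethyl-1,3,2-dioxaborolan-2-yl)benzoate | CCCCCc1cc(B2OC(C)(C)C(C)(C)O2)cc(OC)c1C(=O)OC(C)(C)C | intermediate (not isolated)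
11 | [4-(tert-butoxycarbonyl)-3-methoxy-5-pentylphenyl]boronic acid | CCCCCc1cc(B(O)O)cc(OC)c1C(=O)OC(C)(C)C | intermediate
12 | tert-butyl 4-[(2-heptyl-4,6-dimethoxybenzoyl)oxy]-2-methoxy-6-pentylbenzoate | CCCCCCCc1cc(OC)cc(OC)c1C(=O)Oc1cc(CCCCC)c(C(=O)OC(C)(C)C)c(OC)c1 | intermediate
13 | 4-[(2-heptyl-4,6-dimethoxybenzoyl)oxy]-2-methoxy-6-pentylbenzoic acid (CNP0274910.0, achiral) | CCCCCCCc1cc(OC)cc(OC)c1C(=O)Oc1cc(CCCCC)c(C(=O)O)c(OC)c1 | target

**Totals**
Total step count: 6. Longest linear sequence: 5 (steps 2, 3, 4, 5, 6); step 1 is the convergent branch.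

**Three steps most likely to fail**

1. Step 5 (Chan–Lam esterification). The risks are slow carboxylate transfer from the bulky acid, protodeboronation or phenol formation from 11, and partial loss of the tert-butyl group under Lewis-acidic Cu(OTf)2. The fallback sets out from 11 (and 4) and comes back at 12. Oxidise 11 with H2O2/NaOH in THF at 0 °C to tert-butyl 4-hydroxy-2-methoxy-6-pentylbenzoate F1. In a second flask convert 4 with oxalyl chloride and catalytic DMF in CH2Cl2 into 2-heptyl-4,6-dimethoxybenzoyl chloride F2. Combine F1 and F2 with Et3N and catalytic DMAP in CH2Cl2 at reflux to give 12. This replaces Cu-mediated O-arylation with classical acyl substitution on the phenol.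

2. Step 4 (borylation and one-pot pinacol cleavage). The borylation of the crowded arene may be slow, and the periodate/HCl stage may be incomplete or lose boronic acid on isolation (boroxine formation, protodeboronation). The fallback sets out from 10, this time isolated by filtration through silica, and comes back at 11. Stir 10 with diethanolamine in Et2O so that the sp3 boronate tert-butyl 4-(1,3,6,2-dioxazaborocan-2-yl)-2-methoxy-6-pentylbenzoate F3 crystallises and is filtered off. Shake F3 with 0.5 M HCl/Et2O to release 11. This replaces oxidative destruction of pinacol with transesterification and purification by crystallisation.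

3. Step 1 (dianion alkylation of the electron-rich toluic acid). The risks are incomplete formation of dianion 3, competing ring metalation at C3 between the two methoxy groups, and O-alkylation of the carboxylate. The fallback sets out from 2 and comes back at 4, building the chain before the carboxyl group.
   - Convert 2 with Mg in THF into hexylmagnesium iodide F4.
   - Couple F4 with purchased 3,5-dimethoxybenzyl bromide F5 under Li2CuCl4 catalysis (THF, −10 °C) to give 1-heptyl-3,5-dimethoxybenzene F6.
   - Vilsmeier–Haack formylation of F6 (POCl3, DMF, 0 → 70 °C) attacks the position next to the alkyl chain, para to one OMe and ortho to the other, giving N-[(2-heptyl-4,6-dimethoxyphenyl)methylidene]-N-methylmethanaminium chloride F7.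
   - Aqueous NaOAc hydrolyses F7 to 2-heptyl-4,6-dimethoxybenzaldehyde F8.
   - Pinnick oxidation of F8 (NaClO2, NaH2PO4, 2-methyl-2-butene, t-BuOH/H2O) gives 4.

**Further compounds**
F1 | step 5 | tert-butyl 4-hydroxy-2-methoxy-6-pentylbenzoate | CCCCCc1cc(O)cc(OC)c1C(=O)OC(C)(C)C
F2 | step 5 | 2-heptyl-4,6-dimethoxybenzoyl chloride | CCCCCCCc1cc(OC)cc(OC)c1C(Cl)=O
F3 | step 4 | tert-butyl 4-(1,3,6,2-dioxazaborocan-2-yl)-2-methoxy-6-pentylbenzoate | CCCCCc1cc(B2OCCNCCO2)cc(OC)c1C(=O)OC(C)(C)C
F4 | step 1 | hexylmagnesium iodide | CCCCCC[Mg]I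
F5 | step 1 | 3,5-dimethoxybenzyl bromide (purchased, not made) | COc1cc(CBr)cc(OC)c1
F6 | step 1 | 1-heptyl-3,5-dimethoxybenzene | CCCCCCCc1cc(OC)cc(OC)c1
F7 | step 1 | N-[(2-heptyl-4,6-dimethoxyphenyl)methylidene]-N-methylmethanaminium chloride | CCCCCCCc1cc(OC)cc(OC)c1C=[N+](C)C.[Cl-]
F8 | step 1 | 2-heptyl-4,6-dimethoxybenzaldehyde | CCCCCCCc1cc(OC)cc(OC)c1C=O
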